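## Retrosynthetic overview

1. The target comes from its hexa-silyl ether by fluoride desilylation; the E-stilbene is made late by Heck coupling of a C6 aryl bromide with 4-silyloxystyrene.
2. Key disconnection C2–C3: intermolecular Michael addition of a chiral benzylic sulfonium ylide (C2, ring B) to an o-quinone methide (C3, rings A and C). The phenolate formed then closes the C2–O bond in the same flask, giving the trans-2,3-diaryl-dihydrofuran with both stereocentres.
3. The o-quinone methide comes from an o-hydroxybenzhydryl sulfone, made from an aryl Grignard reagent (ring C) and 4-bromo-2-hydroxy-6-silyloxybenzaldehyde (ring A; its 2,6-dihydroxy precursor is symmetric, so there is no regiochemical question).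
4. The ylide comes from 2,4-bis(silyloxy)benzyl alcohol and isothiocineole, itself made from limonene and sulfur.
5. Ring order: all four benzene rings are bought; the dihydrofuran ring is the only ring formed (key step).

Abbreviations: TIPS = triisopropylsilyl; TIPSO = triisopropylsilyloxy; Ts = 4-methylphenylsulfonyl; TfOH = CF3SO3H.

Assumption: the ylide from the (1R,4R,5R)-sulfide attacks the o-quinone methide with the facial sense it shows toward aldehydes, which corresponds to (2S,3S) here; if the opposite sense is found, the mirror-image sulfide from (S)-limonene is used with nothing else changed.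

## Route

**Step 1**
Reactants: 1 4-bromo-2,6-difluorobenzaldehyde
Product: 2 4-bromo-2,6-dimethoxybenzaldehyde
Conditions: NaOMe (2.5 equiv), MeOH, reflux
Reagents that add atoms: sodium methoxide, [Na+].[O-]C
Why: Both fluorides are ortho to the aldehyde and are displaced by methoxide in a double nucleophilic aromatic substitution (SNAr), while the bromide is a far poorer leaving group and stays.

**Step 2**
Reactants: 2 4-bromo-2,6-dimethoxybenzaldehyde
Product: 3 4-bromo-2,6-dihydroxybenzaldehyde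
Conditions: BBr3 (3 equiv), CH2Cl2, −78 °C → rt; then H2O
Reagents that add atoms: none
Why: Lewis-acid ether cleavage (BBr3 demethylation) is assisted by chelation to the ortho aldehyde and leaves the aryl bromide untouched.

**Step 3**
Reactants: 3 4-bromo-2,6-dihydroxybenzaldehyde
Product: 4 4-bromo-2-hydroxy-6-(TIPSO)benzaldehyde
Conditions: TIPSCl (1.05 equiv), imidazole (2 equiv), CH2Cl2, 0 °C
Reagents that add atoms: triisopropylsilyl chloride, CC(C)[Si](Cl)(C(C)C)C(C)C
Why: O-silylation stops after one group because the remaining hydroxyl is hydrogen-bonded to the aldehyde and hindered, and the two hydroxyls are equivalent so only one product is possible.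

**Step 4**
Reactants: 5 5-bromoresorcinol
Product: 6 1-bromo-3,5-bis(TIPSO)benzene
Conditions: TIPSCl (2.3 equiv), imidazole (4 equiv), DMF, rt
Reagents that add atoms: triisopropylsilyl chloride, CC(C)[Si](Cl)(C(C)C)C(C)C
Why: Standard O-silylation of two unhindered phenols gives a base-stable aryl bromide ready for metalation.

**Step 5**
Reactants: 4 4-bromo-2-hydroxy-6-(TIPSO)benzaldehyde; 6 1-bromo-3,5-bis(TIPSO)benzene
Product: 8 (±)-5-bromo-2-{[3,5-bis(TIPSO)phenyl](hydroxy)methyl}-3-(TIPSO)phenol, via arylmagnesium bromide 7 (not isolated)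
Conditions: 6, Mg, THF, 50 °C; then 4 (7 : 4 = 2.2 : 1), THF, −78 → −20 °C; sat. aq. NH4Cl
Reagents that add atoms: none
Why: Grignard addition to the aldehyde after the first equivalent has deprotonated the phenol; the low temperature and the bulky TIPS group suppress silyl migration, and the racemic carbinol centre is later flattened in the o-quinone methide.

**Step 6**
Reactants: 8 (±)-5-bromo-2-{[3,5-bis(TIPSO)phenyl](hydroxy)methyl}-3-(TIPSO)phenol
Product: 9 (±)-5-bromo-2-{[3,5-bis(TIPSO)phenyl](Ts)methyl}-3-(TIPSO)phenol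
Conditions: p-TolSO2H (1.5 equiv), CH2Cl2, rt
Reagents that add atoms: p-toluenesulfinic acid, Cc1ccc(cc1)S(=O)O
Why: Acid-promoted SN1 substitution through the stabilised o-hydroxybenzhydryl cation, with S-attack of the sulfinic acid, gives the stable sulfone that later releases the o-quinone methide under base.

**Step 7**
Reactants: 10 2,4-dihydroxybenzaldehyde
Product: 11 2,4-bis(TIPSO)benzaldehyde
Conditions: TIPSCl (2.4 equiv), imidazole (5 equiv), DMF, rt → 40 °C
Reagents that add atoms: triisopropylsilyl chloride, CC(C)[Si](Cl)(C(C)C)C(C)C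
Why: Exhaustive O-silylation with excess reagent and gentle warming also caps the chelated ortho hydroxyl.

**Step 8**
Reactants: 11 2,4-bis(TIPSO)benzaldehyde
Product: 12 [2,4-bis(TIPSO)phenyl]methanol
Conditions: NaBH4, MeOH/THF, 0 °C
Reagents that add atoms: none
Why: Borohydride reduction of the aldehyde, with aryl TIPS ethers stable to it and too hindered to migrate at 0 °C.

**Step 9**
Reactants: 13 (R)-(+)-limonene
Product: 14 (1R,4R,5R)-4,7,7-trimethyl-6-thiabicyclo[3.2.1]octane (isothiocineole)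
Conditions: S8 (1 equiv S), γ-terpinene (1 equiv), neat, 110 °C; distillation
Reagents that add atoms: sulfur, S1SSSSSSS1
Why: Radical addition of sulfur across both C=C bonds of limonene, with γ-terpinene as hydrogen donor, gives the bridged sulfide; the existing stereocentre of limonene fixes the two bridgeheads.

**Step 10**
Reactants: 12 [2,4-bis(TIPSO)phenyl]methanol; 14 isothiocineole
Product: 15 (1R,4R,5R)-6-[2,4-bis(TIPSO)benzyl]-4,7,7-trimethyl-6-thiabicyclo[3.2.1]octan-6-ium triflate (one diastereomer at sulfur, benzyl on the open face; the sulfur centre is not written in the SMILES)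
Conditions: 14 (1.3 equiv), TfOH (1.0 equiv), CH2Cl2, −40 → 0 °C; precipitation from pentane
Reagents that add atoms: trifluoromethanesulfonic acid, OS(=O)(=O)C(F)(F)F
Why: The 2,4-disilyloxybenzyl cation released by the strong acid is captured by the soft sulfide on its less hindered lone pair (SN1 S-alkylation of a sulfide by an alcohol with a non-nucleophilic counter-ion).

**Step 11 (key step)**
Reactants: 9 (±)-5-bromo-2-{[3,5-bis(TIPSO)phenyl](Ts)methyl}-3-(TIPSO)phenol; 15 sulfonium triflate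
Product: 19 (2S,3S)-6-bromo-2-[2,4-bis(TIPSO)phenyl]-3-[3,5-bis(TIPSO)phenyl]-4-(TIPSO)-2,3-dihydro-1-benzofuran, via o-quinone methide 16 (not isolated), via sulfonium ylide 17 (not isolated), via betaine 18 (not isolated)
Conditions: 15 (1.3 equiv), Cs2CO3 (3 equiv), CH2Cl2/MeCN 4:1, 0 °C → rt; 14 recovered
Reagents that add atoms: none
Why: Base releases the o-quinone methide from the sulfone and the ylide from the salt, and Michael addition of the ylide re-aromatises ring A and forms C2–C3 irreversibly. The bicyclic sulfide fixes the ylide conformation and shields one face, the aryl groups add anti, and the phenolate then displaces the sulfide by SN2 with inversion at C2 to give the trans-(2S,3S) ring (Michael-initiated ring closure).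

**Step 12**
Reactants: 20 4-hydroxybenzaldehyde
Product: 21 4-(TIPSO)benzaldehyde
Conditions: TIPSCl (1.1 equiv), imidazole (2 equiv), DMF, rt
Reagents that add atoms: triisopropylsilyl chloride, CC(C)[Si](Cl)(C(C)C)C(C)C
Why: Simple O-silylation of an unhindered phenol.

**Step 13**
Reactants: 21 4-(TIPSO)benzaldehyde
Product: 22 4-(TIPSO)styrene
Conditions: Ph3PCH3Br (1.2 equiv), KOt-Bu (1.2 equiv), THF, 0 °C → rt
Reagents that add atoms: methyltriphenylphosphonium bromide, C[P+](c1ccccc1)(c1ccccc1)c1ccccc1.[Br-]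
Why: Wittig methylenation of a non-enolisable aryl aldehyde, with the aryl silyl ether stable to the ylide.

**Step 14**
Reactants: 19 (2S,3S)-6-bromo dihydrobenzofuran; 22 4-(TIPSO)styrene
Product: 23 (2S,3S)-2-[2,4-bis(TIPSO)phenyl]-3-[3,5-bis(TIPSO)phenyl]-4-(TIPSO)-6-{(E)-2-[4-(TIPSO)phenyl]ethenyl}-2,3-dihydro-1-benzofuran
Conditions: 22 (1.5 equiv), Pd2(dba)3 (2.5 mol %), [HP(t-Bu)3]BF4 (10 mol %), Cy2NMe (1.5 equiv), 1,4-dioxane, 60 °C
Reagents that add atoms: none
Why: Heck reaction of the unhindered aryl bromide with the styrene on zerovalent palladium gives the E-alkene by syn insertion and syn β-hydride elimination; the mild amine base touches neither the silyl ethers nor C2 and C3.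

**Step 15**
Reactants: 23 hexa-TIPS ether
Product: 24 (2S,3S)-2-(2,4-dihydroxyphenyl)-3-(3,5-dihydroxyphenyl)-6-[(E)-2-(4-hydroxyphenyl)ethenyl]-2,3-dihydro-1-benzofuran-4-ol (target, CNP0156611.2)
Conditions: TBAF (8 equiv), AcOH (8 equiv), THF, 0 °C → rt, argon
Reagents that add atoms: none
Why: Fluoride cleaves all six aryl silyl ethers, and the acetic acid buffer keeps the phenols protonated so the 2-aryl benzylic ether does not open through a quinone methide and the stereocentres and E-alkene are kept (global desilylation).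

## Compound list

1 | 4-bromo-2,6-difluorobenzaldehyde | O=Cc1c(F)cc(Br)cc1F | starting material
2 | 4-bromo-2,6-dimethoxybenzaldehyde | COc1cc(Br)cc(OC)c1C=O | intermediate
3 | 4-bromo-2,6-dihydroxybenzaldehyde | O=Cc1c(O)cc(Br)cc1O | intermediate
4 | 4-bromo-2-hydroxy-6-(TIPSO)benzaldehyde | O=Cc1c(O)cc(Br)cc1O[Si](C(C)C)(C(C)C)C(C)C | intermediate
5 | 5-bromoresorcinol | Oc1cc(O)cc(Br)c1 | starting material
6 | 1-bromo-3,5-bis(TIPSO)benzene | Brc1cc(O[Si](C(C)C)(C(C)C)C(C)C)cc(O[Si](C(C)C)(C(C)C)C(C)C)c1 | intermediate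
7 | 3,5-bis(TIPSO)phenylmagnesium bromide | Br[Mg]c1cc(O[Si](C(C)C)(C(C)C)C(C)C)cc(O[Si](C(C)C)(C(C)C)C(C)C)c1 | intermediate
8 | (±)-5-bromo-2-{[3,5-bis(TIPSO)phenyl](hydroxy)methyl}-3-(TIPSO)phenol | OC(c1cc(O[Si](C(C)C)(C(C)C)C(C)C)cc(O[Si](C(C)C)(C(C)C)C(C)C)c1)c1c(O)cc(Br)cc1O[Si](C(C)C)(C(C)C)C(C)C | intermediate
9 | (±)-5-bromo-2-{[3,5-bis(TIPSO)phenyl](Ts)methyl}-3-(TIPSO)phenol | Cc1ccc(cc1)S(=O)(=O)C(c1cc(O[Si](C(C)C)(C(C)C)C(C)C)cc(O[Si](C(C)C)(C(C)C)C(C)C)c1)c1c(O)cc(Br)cc1O[Si](C(C)C)(C(C)C)C(C)C | intermediate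
10 | 2,4-dihydroxybenzaldehyde | O=Cc1ccc(O)cc1O | starting material
11 | 2,4-bis(TIPSO)benzaldehyde | O=Cc1ccc(O[Si](C(C)C)(C(C)C)C(C)C)cc1O[Si](C(C)C)(C(C)C)C(C)C | intermediate
12 | [2,4-bis(TIPSO)phenyl]methanol | OCc1ccc(O[Si](C(C)C)(C(C)C)C(C)C)cc1O[Si](C(C)C)(C(C)C)C(C)C | intermediate
13 | (R)-(+)-limonene | CC1=CC[C@@H](CC1)C(C)=C | starting material
14 | (1R,4R,5R)-4,7,7-trimethyl-6-thiabicyclo[3.2.1]octane (isothiocineole) | C[C@@H]1CC[C@@H]2C[C@H]1SC2(C)C | intermediate
15 | (1R,4R,5R)-6-[2,4-bis(TIPSO)benzyl]-4,7,7-trimethyl-6-thiabicyclo[3.2.1]octan-6-ium triflate | C[C@@H]1CC[C@@H]2C[C@H]1[S+](Cc1ccc(O[Si](C(C)C)(C(C)C)C(C)C)cc1O[Si](C(C)C)(C(C)C)C(C)C)C2(C)C.[O-]S(=O)(=O)C(F)(F)F | intermediate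
16 | 3-bromo-6-[3,5-bis(TIPSO)benzylidene]-5-(TIPSO)cyclohexa-2,4-dien-1-one (o-quinone methide, alkene geometry not defined) | O=C1C=C(Br)C=C(O[Si](C(C)C)(C(C)C)C(C)C)C1=Cc1cc(O[Si](C(C)C)(C(C)C)C(C)C)cc(O[Si](C(C)C)(C(C)C)C(C)C)c1 | intermediate
17 | sulfonium ylide of 15 (benzylic carbanion on sulfur) | C[C@@H]1CC[C@@H]2C[C@H]1[S+]([CH-]c1ccc(O[Si](C(C)C)(C(C)C)C(C)C)cc1O[Si](C(C)C)(C(C)C)C(C)C)C2(C)C | intermediate
18 | betaine: 5-bromo-2-{(1S,2R)-1-[3,5-bis(TIPSO)phenyl]-2-[2,4-bis(TIPSO)phenyl]-2-(isothiocineolium-6-yl)ethyl}-3-(TIPSO)phenolate | C[C@@H]1CC[C@@H]2C[C@H]1[S+]([C@@H](c1ccc(O[Si](C(C)C)(C(C)C)C(C)C)cc1O[Si](C(C)C)(C(C)C)C(C)C)[C@@H](c1cc(O[Si](C(C)C)(C(C)C)C(C)C)cc(O[Si](C(C)C)(C(C)C)C(C)C)c1)c1c([O-])cc(Br)cc1O[Si](C(C)C)(C(C)C)C(C)C)C2(C)C | intermediate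
19 | (2S,3S)-6-bromo-2-[2,4-bis(TIPSO)phenyl]-3-[3,5-bis(TIPSO)phenyl]-4-(TIPSO)-2,3-dihydro-1-benzofuran (trans) | Brc1cc(O[Si](C(C)C)(C(C)C)C(C)C)c2c(c1)O[C@H](c1ccc(O[Si](C(C)C)(C(C)C)C(C)C)cc1O[Si](C(C)C)(C(C)C)C(C)C)[C@H]2c1cc(O[Si](C(C)C)(C(C)C)C(C)C)cc(O[Si](C(C)C)(C(C)C)C(C)C)c1 | intermediate
20 | 4-hydroxybenzaldehyde | O=Cc1ccc(O)cc1 | starting material
21 | 4-(TIPSO)benzaldehyde | O=Cc1ccc(O[Si](C(C)C)(C(C)C)C(C)C)cc1 | intermediate
22 | 4-(TIPSO)styrene | C=Cc1ccc(O[Si](C(C)C)(C(C)C)C(C)C)cc1 | intermediate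
23 | (2S,3S)-2-[2,4-bis(TIPSO)phenyl]-3-[3,5-bis(TIPSO)phenyl]-4-(TIPSO)-6-{(E)-2-[4-(TIPSO)phenyl]ethenyl}-2,3-dihydro-1-benzofuran | CC(C)[Si](Oc1ccc(/C=C/c2cc(O[Si](C(C)C)(C(C)C)C(C)C)c3c(c2)O[C@H](c2ccc(O[Si](C(C)C)(C(C)C)C(C)C)cc2O[Si](C(C)C)(C(C)C)C(C)C)[C@H]3c2cc(O[Si](C(C)C)(C(C)C)C(C)C)cc(O[Si](C(C)C)(C(C)C)C(C)C)c2)cc1)(C(C)C)C(C)C | intermediate
24 | (2S,3S)-2-(2,4-dihydroxyphenyl)-3-(3,5-dihydroxyphenyl)-6-[(E)-2-(4-hydroxyphenyl)ethenyl]-2,3-dihydro-1-benzofuran-4-ol | Oc1ccc(/C=C/c2cc(O)c3c(c2)O[C@H](c2ccc(O)cc2O)[C@H]3c2cc(O)cc(O)c2)cc1 | target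

## Count and risks

Total steps: 15. Longest linear sequence: 8 steps (1 → 2 → 3 → 4 → 8 → 9 → 19 → 23 → 24).

Three steps most likely to fail:

**Step 11.** Two partners that each carry an ortho silyloxy group must meet, and both the trans ratio and the ee rest on the chiral ylide. The fallback gives up asymmetric induction and secures the configuration by separation; it sets out from 12 and 9 and comes back at 19. Alcohol 12 is treated with tetrahydrothiophene and TfOH to give the small achiral salt 1-[2,4-bis(TIPSO)benzyl]tetrahydrothiophenium triflate F1. With Cs2CO3 and sulfone 9, its 2,4-bis(TIPSO)benzylidene tetrahydrothiophenium ylide F2 adds to 16 and closes to the racemic trans-dihydrobenzofuran, that is 19 together with the (2R,3R)-enantiomer of 19 F3. Preparative chromatography on a cellulose-based chiral stationary phase then delivers 19.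

**Step 10.** The very electron-rich benzyl sulfonium salt may ionise back or oligomerise on isolation. The fallback never isolates a salt and makes ylide 17 by carbene transfer; it sets out from 11 and comes back at 17 (and so at 19). Aldehyde 11 is condensed with TsNHNH2 in MeOH to N'-[2,4-bis(TIPSO)benzylidene]-4-methylbenzenesulfonohydrazide F4, and NaOMe converts it into its sodium salt F5. In the flask of step 11 (9, Cs2CO3, sulfide 14, BnEt3NCl 10 mol %, Rh2(OAc)4 1 mol %, 1,4-dioxane, 40 °C), F5 slowly releases [2,4-bis(TIPSO)phenyl]diazomethane F6. Its rhodium carbene is passed to 14 to give 17, which is consumed by 16 as before.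

**Step 14.** The Heck coupling may stall or give some 1,1-diarylethene regioisomer that is hard to remove. The fallback uses an alkene partner of fixed geometry in a cross-coupling; it sets out from 21 and comes back at 23. Aldehyde 21 is treated with lithiated bis(pinacolboryl)methane (CH2(Bpin)2, LiTMP, THF, −78 °C → rt; boron-Wittig olefination) to give (E)-2-{2-[4-(TIPSO)phenyl]ethenyl}-4,4,5,5-tetramethyl-1,3,2-dioxaborolane F7. Suzuki–Miyaura coupling of F7 with bromide 19 (Pd(dppf)Cl2, K3PO4, THF/H2O, 60 °C) gives 23.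

## Further compounds

F1 | step 11 | 1-[2,4-bis(TIPSO)benzyl]tetrahydrothiophenium triflate | CC(C)[Si](Oc1ccc(C[S+]2CCCC2)c(O[Si](C(C)C)(C(C)C)C(C)C)c1)(C(C)C)C(C)C.[O-]S(=O)(=O)C(F)(F)F
F2 | step 11 | 2,4-bis(TIPSO)benzylidene tetrahydrothiophenium ylide | CC(C)[Si](Oc1ccc([CH-][S+]2CCCC2)c(O[Si](C(C)C)(C(C)C)C(C)C)c1)(C(C)C)C(C)C
F3 | step 11 | (2R,3R)-enantiomer of 19 | Brc1cc(O[Si](C(C)C)(C(C)C)C(C)C)c2c(c1)O[C@@H](c1ccc(O[Si](C(C)C)(C(C)C)C(C)C)cc1O[Si](C(C)C)(C(C)C)C(C)C)[C@@H]2c1cc(O[Si](C(C)C)(C(C)C)C(C)C)cc(O[Si](C(C)C)(C(C)C)C(C)C)c1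
F4 | step 10 | N'-[2,4-bis(TIPSO)benzylidene]-4-methylbenzenesulfonohydrazide | Cc1ccc(cc1)S(=O)(=O)N/N=C/c1ccc(O[Si](C(C)C)(C(C)C)C(C)C)cc1O[Si](C(C)C)(C(C)C)C(C)C
F5 | step 10 | sodium salt of F4 | [Na+].Cc1ccc(cc1)S(=O)(=O)[N-]/N=C/c1ccc(O[Si](C(C)C)(C(C)C)C(C)C)cc1O[Si](C(C)C)(C(C)C)C(C)C
F6 | step 10 | [2,4-bis(TIPSO)phenyl]diazomethane | [N-]=[N+]=Cc1ccc(O[Si](C(C)C)(C(C)C)C(C)C)cc1O[Si](C(C)C)(C(C)C)C(C)C
F7 | step 14 | (E)-2-{2-[4-(TIPSO)phenyl]ethenyl}-4,4,5,5-tetramethyl-1,3,2-dioxaborolane | CC(C)[Si](Oc1ccc(/C=C/B2OC(C)(C)C(C)(C)O2)cc1)(C(C)C)C(C)C
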